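# Proposed total synthesis of Coloratanin A (20)

## Analysis of the target

Coloratanin A (C25H28O6) is an isoflavone: ring A is fused to the γ-pyranone ring C (O1, C2, C3, C4, C4a, C8a), and ring B sits on C3. Ring A is a fully differentiated phloroglucinol, with O1 on C8a, free hydroxyls on C5 and C7, a prenyl group on C6, hydrogen only on C8 and the C4 carbonyl on C4a. Ring B carries the 4'-hydroxyl and, ortho to it on C3', a 3-hydroxy-3-methylbutyl chain, a second C5 unit at the hydrated oxidation level. There is no stereocentre and no stereogenic double bond, so the problem is one of regiochemistry and chemoselectivity. The sensitive groups are the prenyl olefin between two phenols (acid closes a chroman), the tertiary alcohol near the 4'-hydroxyl (acid closes a 2,2-dimethylchroman), C2 of the pyranone (nucleophiles and strong base open ring C) and the electron-rich rings (oxidants). The hard point is the prenyl group at C6 and not at C8: the two carbons differ only in which neighbouring oxygen lies in ring C, so closing ring C at oxygen from a 2-acyl-4-prenylphloroglucinol means choosing between two nearly equal hydroxyls. The feature used here is that C6 is para to C8a. Once O1 is attached to C8a as an aryl ether, ring A has a local twofold axis through C8a and C6, and C4a and C8 become equivalent; closing ring C at the C4–C4a bond therefore cannot give the 8-prenyl isomer. The two C5 chains are brought in on separate fragments, so they never have to be told apart in one molecule.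

## Retrosynthetic reasoning

**20 from 19.** The three phenols are unmasked from methoxymethyl ethers and the tertiary alcohol from a triethylsilyl ether in one acid solvolysis. Nothing in the skeleton changes; the forward step only has to be faster than protonation of the prenyl olefin.

**19 from 16 (C4–C4a).** Ring C is cut at the carbon–carbon bond between the carbonyl carbon C4 and the ring-A carbon C4a, not at O1–C2 as usual. The precursor 16 is a 3-aryloxy-2-arylacrylic acid in which O1 is already bonded to the ring-A carbon para to the prenyl group. The two carbons ortho to O1 in 16 are equivalent, so an intramolecular Friedel–Crafts acylation (through 17 and 18) can only give the 6-prenyl chromone. The step builds the pyranone, installs the full isoflavone skeleton and settles the C6/C8 question by symmetry. It has to tolerate the prenyl olefin, the acetals and the silyl ether.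

**16 from 15, and 15 from 6 + 14 (O1–C2).** The acid comes from its methyl ester 15. 15 is cut at the vinyl ether bond into phenol 6 and the enol sulfonate 14, a vinylogous mixed anhydride, so the forward reaction is a nucleophilic vinylic substitution by the only free phenol of 6. This is the convergent point: the two halves are of similar size and each carries one of the two C5 chains.

**6 from 4, 4 from 2, 2 from 1.** In 6 the free hydroxyl is para to the prenyl group and the other two oxygens are protected alike. This oxygen is introduced on 4 at the one C–H that is not ortho to any substituent, by sterically governed C–H borylation (boronate 5) and oxidation. The prenyl C–C bond of 4 is cut back to 2, where the carbon between the two acetal oxygens is the unique site of directed lithiation (aryllithium 3). 2 is the bis-acetal of resorcinol 1. Every position on ring A is thus fixed by the symmetry of 2.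

**14 from 12.** C2 of the chromone is a one-carbon unit at the formate oxidation level. 14 is cut at the C2–C3 bond back to the arylacetate 12; the forward reaction is a crossed Claisen condensation with a formate ester, and the enolate 13 is trapped on oxygen as the sulfonate.

**12 from 8 + 10, 8 from 7, 10 from 9.** The saturated chain of ring B is cut at the aryl–CH2 bond: a B-alkyl Suzuki–Miyaura coupling joins aryl bromide 8 and the borane 11 made from olefin 10. The tertiary oxygen is already in place in 9, so no hydration of a prenyl group is needed. 8 and 10 are the protected forms of the purchased compounds 7 and 9.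

## Alternatives that were turned down

**Alternative 1:** the textbook deoxybenzoin route. Disconnection: ring C at O1–C2 and C2–C3, then the C4–C4a bond between the rings. Forward: Houben–Hoesch or boron-trifluoride-mediated acylation of 2-prenylphloroglucinol A1 with the ring-B arylacetic acid gives deoxybenzoin A2, and a formylating agent then closes ring C at oxygen. Turned down because in A2 the ketone is flanked by two free hydroxyls of nearly equal acidity and nucleophilicity. Closure through one gives the target and through the other the 8-prenyl isomer A3, and nothing in the structure biases the choice; a bias would have to be bought with extra protecting-group steps. The acylation and formylation also use strong Lewis or Brønsted acid with heating, which should add the ortho phenols of A1 and A2 to the prenyl olefin and ionise the tertiary alcohol.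

**Alternative 2:** convergent Suzuki–Miyaura union at C3–C1'. Disconnection: the bond between ring C and ring B. Forward: palladium-catalysed coupling of 3-iodochromone A4 with aryl boronate A5. Turned down because it is the route most chemists would draw today and it only relocates the problem. A4 still needs a ring A with the prenyl group at C6, so the same choice between two hydroxyls returns at its acetophenone precursor. The usual iodine-mediated cyclisation to A4 also exposes the prenyl olefin to an iodonium source. The count is about six steps to A4 and four to A5 before the coupling, with no gain in regiochemical certainty.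

**Alternative 3:** biomimetic oxidative 1,2-aryl shift. Disconnection: the C3–C1' bond is traced back to a C2–C1' bond in 2'-hydroxychalcone A6. Forward: a trivalent thallium salt or a hypervalent iodine oxidant in methanol moves ring B from C2 to C3, and acid closes ring C. Turned down because these oxidants are electrophiles for olefins and for electron-rich arenes, so the prenyl olefin of A6 should be oxidised in competition with the enone. Both C5 chains would then have to be added after the rearrangement, which brings back unselective C6/C8 prenylation. The step also needs an acidic cyclisation, and the acetophenone half of A6 again requires two differentiated ortho hydroxyls.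

Key step: step 10

Assumption: methyl 2-(3-bromo-4-hydroxyphenyl)acetate 7 is taken as a purchased compound. Compounds 13–18 are drawn with the (Z) double bond that enolate trapping and substitution with retention should give; the key step does not depend on this geometry.

## Route

**Step 1**
Reactants: 1 resorcinol
Product: 2 1,3-bis(methoxymethoxy)benzene
Conditions: MOMCl (2.5 equiv), i-Pr2NEt (3 equiv), CH2Cl2, 0 °C to rt
Reagents that add atoms: chloromethyl methyl ether, COCCl
Why: O-alkylation of both phenols under amine base; the acetals later direct the lithiation and are removable with mild acid.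

**Step 2**
Reactants: 2 1,3-bis(methoxymethoxy)benzene
Product: 4 1,3-bis(methoxymethoxy)-2-(3-methylbut-2-en-1-yl)benzene, via aryllithium 3 (not isolated)
Conditions: n-BuLi (1.1 equiv), THF, 0 °C to rt; then CuBr·SMe2 (10 mol%), prenyl bromide (1.3 equiv), −78 °C to rt
Reagents that add atoms: 1-bromo-3-methylbut-2-ene (prenyl bromide), CC(C)=CCBr
Why: Directed ortho-metalation: both acetal groups chelate lithium, so deprotonation should occur only at the carbon between them; copper-catalysed allylic substitution should then give the linear prenyl arene.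

**Step 3**
Reactants: 4 1,3-bis(methoxymethoxy)-2-(3-methylbut-2-en-1-yl)benzene
Product: 6 3,5-bis(methoxymethoxy)-4-(3-methylbut-2-en-1-yl)phenol, via boronate 5 (not isolated)
Conditions: [Ir(OMe)(cod)]2 (1.5 mol%), 4,4'-di-tert-butyl-2,2'-bipyridine (3 mol%), B2pin2 (1.0 equiv), THF, 65 °C; then 30% H2O2, 2 M NaOH, 0 °C
Reagents that add atoms: hydrogen peroxide, OO
Why: Iridium-catalysed C–H borylation is sterically governed, and the C–H para to the prenyl group is the only one of 4 not ortho to a substituent; alkaline peroxide then oxidises the boronate (aryl shift from boron to oxygen) and should leave the olefin alone, since hydroperoxide anion does not epoxidise unactivated alkenes.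

**Step 4**
Reactants: 7 methyl 2-(3-bromo-4-hydroxyphenyl)acetate
Product: 8 methyl 2-[3-bromo-4-(methoxymethoxy)phenyl]acetate
Conditions: MOMCl (1.5 equiv), i-Pr2NEt (2 equiv), CH2Cl2, 0 °C to rt
Reagents that add atoms: chloromethyl methyl ether, COCCl
Why: O-alkylation of the phenol; the same acetal as on ring A allows one final deprotection.

**Step 5**
Reactants: 9 2-methylbut-3-en-2-ol
Product: 10 triethyl[(2-methylbut-3-en-2-yl)oxy]silane
Conditions: TESOTf (1.1 equiv), 2,6-lutidine (1.5 equiv), CH2Cl2, 0 °C
Reagents that add atoms: triethylsilyl trifluoromethanesulfonate, CC[Si](CC)(CC)OS(=O)(=O)C(F)(F)F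
Why: Silylation of a hindered tertiary alcohol with a silyl triflate and a hindered base; the silyl ether keeps the alcohol out of the borane, enolate and acyl chloride chemistry that follows.

**Step 6**
Reactants: 8 methyl 2-[3-bromo-4-(methoxymethoxy)phenyl]acetate; 10 triethyl[(2-methylbut-3-en-2-yl)oxy]silane
Product: 12 methyl 2-{4-(methoxymethoxy)-3-[3-methyl-3-(triethylsilyloxy)butyl]phenyl}acetate, via alkylborane 11 (not isolated)
Conditions: 10, 9-BBN-H (1.2 equiv), THF, 0 °C to rt; then 8, PdCl2(dppf) (5 mol%), 3 M aq. K3PO4 (3 equiv), DMF, 60 °C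
Reagents that add atoms: none
Why: Anti-Markovnikov hydroboration places boron on the terminal carbon (the inner carbon adjoins a quaternary centre), and the B-alkyl Suzuki–Miyaura coupling joins it to the aryl bromide; the methyl ester should survive phosphate base at this temperature.

**Step 7**
Reactants: 12 methyl 2-{4-(methoxymethoxy)-3-[3-methyl-3-(triethylsilyloxy)butyl]phenyl}acetate
Product: 14 methyl (Z)-2-{4-(methoxymethoxy)-3-[3-methyl-3-(triethylsilyloxy)butyl]phenyl}-3-(tosyloxy)prop-2-enoate, via sodium enolate 13 (not isolated)
Conditions: NaH (1.3 equiv), HCO2Me (5 equiv), THF, 0 °C to rt; then TsCl (1.3 equiv), 0 °C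
Reagents that add atoms: methyl formate, COC=O; 4-methylbenzenesulfonyl chloride, Cc1ccc(cc1)S(=O)(=O)Cl
Why: Crossed Claisen condensation of the arylacetate with the formate ester gives the chelated sodium enolate, which is trapped on oxygen by the sulfonyl chloride; chelation should place the sulfonate cis to the ester.

**Step 8**
Reactants: 6 3,5-bis(methoxymethoxy)-4-(3-methylbut-2-en-1-yl)phenol; 14 methyl (Z)-2-{4-(methoxymethoxy)-3-[3-methyl-3-(triethylsilyloxy)butyl]phenyl}-3-(tosyloxy)prop-2-enoate
Product: 15 methyl (Z)-3-[3,5-bis(methoxymethoxy)-4-(3-methylbut-2-en-1-yl)phenoxy]-2-{4-(methoxymethoxy)-3-[3-methyl-3-(triethylsilyloxy)butyl]phenyl}prop-2-enoate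
Conditions: Cs2CO3 (1.5 equiv), MeCN, 0 °C to rt
Reagents that add atoms: none
Why: Nucleophilic vinylic substitution by addition–elimination: the enol sulfonate is a vinylogous mixed anhydride, so the phenoxide should attack C3 and expel the sulfonate, with retention expected; 6 has only one free hydroxyl, which fixes O1 para to the prenyl group.

**Step 9**
Reactants: 15 methyl (Z)-3-[3,5-bis(methoxymethoxy)-4-(3-methylbut-2-en-1-yl)phenoxy]-2-{4-(methoxymethoxy)-3-[3-methyl-3-(triethylsilyloxy)butyl]phenyl}prop-2-enoate
Product: 16 (Z)-3-[3,5-bis(methoxymethoxy)-4-(3-methylbut-2-en-1-yl)phenoxy]-2-{4-(methoxymethoxy)-3-[3-methyl-3-(triethylsilyloxy)butyl]phenyl}prop-2-enoic acid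
Conditions: LiOH·H2O (3 equiv), THF/H2O 3:1, rt; then 0.5 M HCl to pH 4, 0 °C
Reagents that add atoms: lithium hydroxide, [Li+].[OH-]
Why: Saponification by acyl substitution, as is usual for 3-aryloxyacrylates; methanol is left out so that no alkoxide can exchange the aryloxy group at C3, and the brief cold acidification should not touch the acetals or the silyl ether.

**Step 10**
Reactants: 16 (Z)-3-[3,5-bis(methoxymethoxy)-4-(3-methylbut-2-en-1-yl)phenoxy]-2-{4-(methoxymethoxy)-3-[3-methyl-3-(triethylsilyloxy)butyl]phenyl}prop-2-enoic acid
Product: 19 5,7-bis(methoxymethoxy)-3-{4-(methoxymethoxy)-3-[3-methyl-3-(triethylsilyloxy)butyl]phenyl}-6-(3-methylbut-2-en-1-yl)-4H-chromen-4-one, via acid chloride 17 (not isolated), via acyl triflate 18 (not isolated)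
Conditions: 1-chloro-N,N,2-trimethylprop-1-en-1-amine (1.1 equiv), CH2Cl2, 0 °C to rt; then AgOTf (1.2 equiv), 2,6-di-tert-butyl-4-methylpyridine (2 equiv), CH2Cl2 (0.01 M), −40 to 0 °C
Reagents that add atoms: none
Why: The chloroenamine turns 16 into acid chloride 17 under neutral conditions (the by-product is an amide, no HCl is released), and AgOTf exchanges chloride for triflate to give mixed anhydride 18, which ionises to an acylium ion. This cation is a vinylogous oxocarbenium ion (O1 to C2=C3 to C4), so the C2=C3 bond order drops and the two geometries interconvert; only the one that holds ring A next to C4 can close, so the geometric purity of 16 is not decisive. Ring C closes by intramolecular Friedel–Crafts acylation: C4 attacks the ring-A carbon ortho to O1 and forms the C4–C4a bond in a six-membered closure that is exo to the C=O bond, and the hindered pyridine takes the proton of the σ-complex and buffers the triflic acid. The closest known reaction types are the acid-mediated cyclisation of 3-aryloxyacrylic acids to chromones and the silver-triflate-promoted Friedel–Crafts acylation by acid chlorides. Regioselectivity needs no control, because O1 lies on the local twofold axis of ring A through C8a and C6, the two ortho carbons are equivalent and either closure gives the 6-prenyl chromone. The attacked carbon is ortho and para to the two acetal oxygens and so should be far more nucleophilic than the prenyl olefin, which cannot reach C4 in a reasonable ring size; ring B could only close a four-membered ring. No stereocentre is formed. The chemoselectivity needed is survival of the prenyl olefin, the acetals and the tertiary silyl ether, which the buffered medium, low temperature and high dilution should secure.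

**Step 11**
Reactants: 19 5,7-bis(methoxymethoxy)-3-{4-(methoxymethoxy)-3-[3-methyl-3-(triethylsilyloxy)butyl]phenyl}-6-(3-methylbut-2-en-1-yl)-4H-chromen-4-one
Product: 20 Coloratanin A
Conditions: 3 M aq. HCl/MeOH 1:10, rt to 40 °C
Reagents that add atoms: none
Why: Acid-catalysed transacetalisation of the three aryl methoxymethyl ethers and methanolysis of the silyl ether; both go through oxygen-stabilised cations and should be much faster than protonation of the trisubstituted olefin or ionisation of the unactivated tertiary alcohol.

## Compound list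

1 | resorcinol | Oc1cccc(O)c1 | starting material
2 | 1,3-bis(methoxymethoxy)benzene | COCOc1cccc(OCOC)c1 | intermediate
3 | [2,6-bis(methoxymethoxy)phenyl]lithium | [Li]c1c(OCOC)cccc1OCOC | intermediate (not isolated)
4 | 1,3-bis(methoxymethoxy)-2-(3-methylbut-2-en-1-yl)benzene | COCOc1cccc(OCOC)c1CC=C(C)C | intermediate
5 | 2-[3,5-bis(methoxymethoxy)-4-(3-methylbut-2-en-1-yl)phenyl]-4,4,5,5-tetramethyl-1,3,2-dioxaborolane | COCOc1cc(B2OC(C)(C)C(C)(C)O2)cc(OCOC)c1CC=C(C)C | intermediate (not isolated)
6 | 3,5-bis(methoxymethoxy)-4-(3-methylbut-2-en-1-yl)phenol | COCOc1cc(O)cc(OCOC)c1CC=C(C)C | intermediate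
7 | methyl 2-(3-bromo-4-hydroxyphenyl)acetate | COC(=O)Cc1ccc(O)c(Br)c1 | starting material
8 | methyl 2-[3-bromo-4-(methoxymethoxy)phenyl]acetate | COCOc1ccc(CC(=O)OC)cc1Br | intermediate
9 | 2-methylbut-3-en-2-ol | C=CC(C)(C)O | starting material
10 | triethyl[(2-methylbut-3-en-2-yl)oxy]silane | C=CC(C)(C)O[Si](CC)(CC)CC | intermediate
11 | 9-[3-methyl-3-(triethylsilyloxy)butyl]-9-borabicyclo[3.3.1]nonane | CC[Si](CC)(CC)OC(C)(C)CCB1C2CCCC1CCC2 | intermediate (not isolated)
12 | methyl 2-{4-(methoxymethoxy)-3-[3-methyl-3-(triethylsilyloxy)butyl]phenyl}acetate | COCOc1ccc(CC(=O)OC)cc1CCC(C)(C)O[Si](CC)(CC)CC | intermediate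
13 | sodium (Z)-3-methoxy-2-{4-(methoxymethoxy)-3-[3-methyl-3-(triethylsilyloxy)butyl]phenyl}-3-oxoprop-1-en-1-olate | COC(=O)/C(c1ccc(OCOC)c(CCC(C)(C)O[Si](CC)(CC)CC)c1)=C\[O-].[Na+] | intermediate (not isolated)
14 | methyl (Z)-2-{4-(methoxymethoxy)-3-[3-methyl-3-(triethylsilyloxy)butyl]phenyl}-3-(tosyloxy)prop-2-enoate | COC(=O)/C(c1ccc(OCOC)c(CCC(C)(C)O[Si](CC)(CC)CC)c1)=C\OS(=O)(=O)c1ccc(C)cc1 | intermediate
15 | methyl (Z)-3-[3,5-bis(methoxymethoxy)-4-(3-methylbut-2-en-1-yl)phenoxy]-2-{4-(methoxymethoxy)-3-[3-methyl-3-(triethylsilyloxy)butyl]phenyl}prop-2-enoate | COC(=O)/C(c1ccc(OCOC)c(CCC(C)(C)O[Si](CC)(CC)CC)c1)=C\Oc1cc(OCOC)c(CC=C(C)C)c(OCOC)c1 | intermediate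
16 | (Z)-3-[3,5-bis(methoxymethoxy)-4-(3-methylbut-2-en-1-yl)phenoxy]-2-{4-(methoxymethoxy)-3-[3-methyl-3-(triethylsilyloxy)butyl]phenyl}prop-2-enoic acid | OC(=O)/C(c1ccc(OCOC)c(CCC(C)(C)O[Si](CC)(CC)CC)c1)=C\Oc1cc(OCOC)c(CC=C(C)C)c(OCOC)c1 | intermediate
17 | (Z)-3-[3,5-bis(methoxymethoxy)-4-(3-methylbut-2-en-1-yl)phenoxy]-2-{4-(methoxymethoxy)-3-[3-methyl-3-(triethylsilyloxy)butyl]phenyl}prop-2-enoyl chloride | ClC(=O)/C(c1ccc(OCOC)c(CCC(C)(C)O[Si](CC)(CC)CC)c1)=C\Oc1cc(OCOC)c(CC=C(C)C)c(OCOC)c1 | intermediate (not isolated)
18 | (Z)-3-[3,5-bis(methoxymethoxy)-4-(3-methylbut-2-en-1-yl)phenoxy]-2-{4-(methoxymethoxy)-3-[3-methyl-3-(triethylsilyloxy)butyl]phenyl}prop-2-enoic trifluoromethanesulfonic anhydride | FC(F)(F)S(=O)(=O)OC(=O)/C(c1ccc(OCOC)c(CCC(C)(C)O[Si](CC)(CC)CC)c1)=C\Oc1cc(OCOC)c(CC=C(C)C)c(OCOC)c1 | intermediate (not isolated)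
19 | 5,7-bis(methoxymethoxy)-3-{4-(methoxymethoxy)-3-[3-methyl-3-(triethylsilyloxy)butyl]phenyl}-6-(3-methylbut-2-en-1-yl)-4H-chromen-4-one | COCOc1cc2occ(-c3ccc(OCOC)c(CCC(C)(C)O[Si](CC)(CC)CC)c3)c(=O)c2c(OCOC)c1CC=C(C)C | intermediate
20 | Coloratanin A, 5,7-dihydroxy-3-[4-hydroxy-3-(3-hydroxy-3-methylbutyl)phenyl]-6-(3-methylbut-2-en-1-yl)-4H-chromen-4-one | CC(C)=CCc1c(O)cc2occ(-c3ccc(O)c(CCC(C)(C)O)c3)c(=O)c2c1O | target

## Step count and least certain steps

Total: 11 steps. Longest linear sequence: 7 steps (steps 1, 2, 3, 8, 9, 10, 11; the ring-B branch through steps 4, 6, 7 is equally long).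

**Step 10 (key step).** The most likely failure is capture of the acylium ion or of traces of triflic acid by the nucleophilic prenyl olefin or by the acetal oxygens, in competition with ring closure; incomplete ionisation would also slow the rotation about C2=C3 that any (E) isomer needs. The fallback keeps the symmetry argument but avoids any acyl cation. It sets out from 6 and 12 and comes back at 19. Ester 12 is saponified (LiOH, THF/H2O) to the arylacetic acid F1, which is esterified with 6 (EDC·HCl, DMAP, CH2Cl2) to the aryl ester F2. Irradiation at 254 nm in degassed MeCN should bring about a photo-Fries rearrangement; the para position is blocked by the prenyl group and the two ortho carbons are equivalent, so one 2-hydroxydeoxybenzoin F3 is expected, whose only free phenol is the oxygen para to the prenyl group. Heating F3 with N,N-dimethylformamide dimethyl acetal in toluene at 90 °C gives the enaminone F4 (not isolated), which closes at that oxygen with loss of dimethylamine to 19.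

**Step 3.** The iridium boryl and hydride species may hydroborate or isomerise the prenyl olefin instead of, or besides, borylating the arene. The fallback reverses the order so that no olefin is present during borylation. It sets out from 2 and comes back at 6. Compound 2 is borylated under the same catalyst to the boronate F5 (not isolated) and oxidised with alkaline peroxide to 3,5-bis(methoxymethoxy)phenol F6. Silylation (TIPSCl, imidazole, DMF) gives the triisopropylsilyl ether F7. n-BuLi in THF at 0 °C should lithiate only between the two acetal groups to the aryllithium F8 (not isolated), since the bulky silyl ether does not direct. Copper-catalysed prenylation then gives the prenylated silyl ether F9, and TBAF in THF returns 6.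

**Step 8.** The phenoxide may attack sulfur (sulfonyl transfer) or react through a ring carbon instead of oxygen, and base may erode the double-bond geometry. The fallback forms the same C–O bond by cross-coupling instead of addition–elimination. It sets out from the sodium enolate 13 and comes back at 15. The enolate is trapped with N-phenylbis(trifluoromethanesulfonimide) to the enol triflate F10, which is coupled with 6 under zerovalent palladium catalysis (Pd2(dba)3, 2-(di-tert-butylphosphino)biphenyl, K3PO4, toluene, 80 °C) by oxidative addition, phenoxide exchange and C–O reductive elimination.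

**Step 11.** Once the 5- and 7-hydroxyls are free, prolonged acid may add them across the prenyl olefin (chroman formation), or ionise the tertiary alcohol and close it onto the 4'-hydroxyl. The fallback removes the acetals without a protic acid. It sets out from 19 and comes back at 20. Treatment with TMSOTf and 2,2'-bipyridyl in CH2Cl2 at 0 °C should convert the three aryl acetals into aryl silyl ethers, giving the tris(trimethylsilyl) ether F11; TBAF buffered with acetic acid in THF at 0 °C then cleaves all four silyl ethers to 20.

## Further compounds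

F1 | step 10 | 2-{4-(methoxymethoxy)-3-[3-methyl-3-(triethylsilyloxy)butyl]phenyl}acetic acid | COCOc1ccc(CC(O)=O)cc1CCC(C)(C)O[Si](CC)(CC)CC
F2 | step 10 | 3,5-bis(methoxymethoxy)-4-(3-methylbut-2-en-1-yl)phenyl 2-{4-(methoxymethoxy)-3-[3-methyl-3-(triethylsilyloxy)butyl]phenyl}acetate | COCOc1ccc(CC(=O)Oc2cc(OCOC)c(CC=C(C)C)c(OCOC)c2)cc1CCC(C)(C)O[Si](CC)(CC)CC
F3 | step 10 | 1-[6-hydroxy-2,4-bis(methoxymethoxy)-3-(3-methylbut-2-en-1-yl)phenyl]-2-{4-(methoxymethoxy)-3-[3-methyl-3-(triethylsilyloxy)butyl]phenyl}ethan-1-one | COCOc1cc(O)c(C(=O)Cc2ccc(OCOC)c(CCC(C)(C)O[Si](CC)(CC)CC)c2)c(OCOC)c1CC=C(C)C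
F4 | step 10 | (E)-3-(dimethylamino)-1-[6-hydroxy-2,4-bis(methoxymethoxy)-3-(3-methylbut-2-en-1-yl)phenyl]-2-{4-(methoxymethoxy)-3-[3-methyl-3-(triethylsilyloxy)butyl]phenyl}prop-2-en-1-one | COCOc1cc(O)c(C(=O)/C(=C/N(C)C)c2ccc(OCOC)c(CCC(C)(C)O[Si](CC)(CC)CC)c2)c(OCOC)c1CC=C(C)C
F5 | step 3 | 2-[3,5-bis(methoxymethoxy)phenyl]-4,4,5,5-tetramethyl-1,3,2-dioxaborolane | COCOc1cc(OCOC)cc(B2OC(C)(C)C(C)(C)O2)c1
F6 | step 3 | 3,5-bis(methoxymethoxy)phenol | COCOc1cc(O)cc(OCOC)c1
F7 | step 3 | [3,5-bis(methoxymethoxy)phenoxy]tri(propan-2-yl)silane | COCOc1cc(O[Si](C(C)C)(C(C)C)C(C)C)cc(OCOC)c1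
F8 | step 3 | {2,6-bis(methoxymethoxy)-4-[tri(propan-2-yl)silyloxy]phenyl}lithium | [Li]c1c(OCOC)cc(O[Si](C(C)C)(C(C)C)C(C)C)cc1OCOC
F9 | step 3 | [3,5-bis(methoxymethoxy)-4-(3-methylbut-2-en-1-yl)phenoxy]tri(propan-2-yl)silane | COCOc1cc(O[Si](C(C)C)(C(C)C)C(C)C)cc(OCOC)c1CC=C(C)C
F10 | step 8 | methyl (Z)-2-{4-(methoxymethoxy)-3-[3-methyl-3-(triethylsilyloxy)butyl]phenyl}-3-{[(trifluoromethyl)sulfonyl]oxy}prop-2-enoate | COC(=O)/C(c1ccc(OCOC)c(CCC(C)(C)O[Si](CC)(CC)CC)c1)=C\OS(=O)(=O)C(F)(F)F
F11 | step 11 | 3-{3-[3-methyl-3-(triethylsilyloxy)butyl]-4-(trimethylsilyloxy)phenyl}-6-(3-methylbut-2-en-1-yl)-5,7-bis(trimethylsilyloxy)-4H-chromen-4-one | C[Si](C)(C)Oc1cc2occ(-c3ccc(O[Si](C)(C)C)c(CCC(C)(C)O[Si](CC)(CC)CC)c3)c(=O)c2c(O[Si](C)(C)C)c1CC=C(C)C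
A1 | alternative 1 | 2-(3-methylbut-2-en-1-yl)benzene-1,3,5-triol | CC(C)=CCc1c(O)cc(O)cc1O
A2 | alternative 1 | 2-[4-hydroxy-3-(3-hydroxy-3-methylbutyl)phenyl]-1-[2,4,6-trihydroxy-3-(3-methylbut-2-en-1-yl)phenyl]ethan-1-one | CC(C)=CCc1c(O)cc(O)c(C(=O)Cc2ccc(O)c(CCC(C)(C)O)c2)c1O
A3 | alternative 1 | 5,7-dihydroxy-3-[4-hydroxy-3-(3-hydroxy-3-methylbutyl)phenyl]-8-(3-methylbut-2-en-1-yl)-4H-chromen-4-one | CC(C)=CCc1c(O)cc(O)c2c(=O)c(-c3ccc(O)c(CCC(C)(C)O)c3)coc12
A4 | alternative 2 | 3-iodo-5,7-bis(methoxymethoxy)-6-(3-methylbut-2-en-1-yl)-4H-chromen-4-one | COCOc1cc2occ(I)c(=O)c2c(OCOC)c1CC=C(C)C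
A5 | alternative 2 | 2-{4-(methoxymethoxy)-3-[3-methyl-3-(triethylsilyloxy)butyl]phenyl}-4,4,5,5-tetramethyl-1,3,2-dioxaborolane | COCOc1ccc(B2OC(C)(C)C(C)(C)O2)cc1CCC(C)(C)O[Si](CC)(CC)CC
A6 | alternative 3 | (E)-1-[6-hydroxy-2,4-bis(methoxymethoxy)-3-(3-methylbut-2-en-1-yl)phenyl]-3-{4-(methoxymethoxy)-3-[3-methyl-3-(triethylsilyloxy)butyl]phenyl}prop-2-en-1-one | COCOc1cc(O)c(C(=O)/C=C/c2ccc(OCOC)c(CCC(C)(C)O[Si](CC)(CC)CC)c2)c(OCOC)c1CC=C(C)C
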